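Ring A of the isoflavone is disconnected at C4a–C5 and C8–C8a. Its 1,3-related C5 and C7 hydroxyls, with C5 beside C4a, map onto a 1,1,3-trioxygenated butadiene (C5–C8) that is added across the C4a=C8a double bond of a preformed 3-aryl-4-pyranone (ring C carrying complete ring B). A phenylsulfonyl group on C4a activates that bond, directs the diene and leaves as sulfinate, so one operation builds ring A, aromatises it and delivers both phenols unprotected. The precursor is the 2'-O-benzyl 3-aryl-5-(phenylsulfonyl)-4H-pyran-4-one; its tertiary hydroxyl is silylated in the flask so that no proton source meets the ketene acetal. Hydrogenolysis of the single benzyl ether then gives the target.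

Key step: step 10

Assumption: the alkene geometry of 4, 12, 15 and of diene 17 about C1=C2 has no bearing on the outcome, since each of these double bonds is consumed; 17 is drawn as its 1E isomer.

Step 1
Reactants: 1 2-hydroxy-4,5-dimethoxybenzaldehyde
Product: 2 2-hydroxy-3-iodo-4,5-dimethoxybenzaldehyde
Conditions: N-iodosuccinimide, TsOH·H2O (10 mol%), MeCN, 0 °C → rt
Reagents that add atoms: N-iodosuccinimide, O=C1CCC(=O)N1I
Why: Electrophilic aromatic iodination should go to C3 alone, the only free position ortho to the phenol (the para position carries OMe), which is further activated by the 4-methoxy group and lies meta to the aldehyde.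

Step 2
Reactants: 2 2-hydroxy-3-iodo-4,5-dimethoxybenzaldehyde
Product: 3 2-(benzyloxy)-3-iodo-4,5-dimethoxybenzaldehyde
Conditions: BnBr, K2CO3, DMF, 60 °C
Reagents that add atoms: benzyl bromide, BrCc1ccccc1
Why: Williamson etherification of the phenoxide; the benzyl ether is chosen because it withstands every later acid, base and organolithium step and falls under neutral hydrogenolysis at the end.

Step 3
Reactants: 3 2-(benzyloxy)-3-iodo-4,5-dimethoxybenzaldehyde
Product: 4 2-(benzyloxy)-3-iodo-4,5-dimethoxy-1-[2-(methylsulfanyl)-2-(methylsulfinyl)ethenyl]benzene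
Conditions: CH3S(O)CH2SCH3, benzyltrimethylammonium hydroxide (40% in MeOH), THF, reflux
Reagents that add atoms: methyl (methylsulfanyl)methyl sulfoxide, CSCS(C)=O
Why: Knoevenagel-type condensation of the non-enolisable aldehyde with the carbanion of the formaldehyde dithioacetal S-oxide should give the ketene dithioacetal S-oxide, the aldehyde carbon becoming the future C3 of the pyranone.

Step 4
Reactants: 4 2-(benzyloxy)-3-iodo-4,5-dimethoxy-1-[2-(methylsulfanyl)-2-(methylsulfinyl)ethenyl]benzene
Product: 5 methyl 2-[2-(benzyloxy)-3-iodo-4,5-dimethoxyphenyl]acetate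
Conditions: HCl (ca. 3 M in MeOH), rt → 40 °C
Reagents that add atoms: methanol, CO
Why: Acid-induced methanolysis of a ketene dithioacetal S-oxide (protonation at the benzylic carbon, addition of methanol, loss of both sulfur groups as dimethyl disulfide) is an established one-carbon homologation of ArCHO to ArCH2CO2Me, and it is run before the acid-sensitive tertiary alcohol exists.

Step 5
Reactants: 5 methyl 2-[2-(benzyloxy)-3-iodo-4,5-dimethoxyphenyl]acetate; 6 2-methylbut-3-en-2-ol
Product: 8 methyl 2-[2-(benzyloxy)-3-(3-hydroxy-3-methylbutyl)-4,5-dimethoxyphenyl]acetate, via B-(3-hydroxy-3-methylbutyl)-9-BBN 7 (not isolated)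
Conditions: 6, 9-BBN (2.1 equiv per 6), THF, 0 °C → rt; then 3 M aq K3PO4, 5, Pd(OAc)2, SPhos (2-dicyclohexylphosphino-2',6'-dimethoxybiphenyl), THF, 60 °C
Reagents that add atoms: none
Why: Anti-Markovnikov hydroboration of the terminal alkene followed by B-alkyl Suzuki–Miyaura coupling installs the side chain at its final oxidation level, so no alkene has to be hydrogenated beside the benzyl ether; the extra 9-BBN covers the tertiary hydroxyl and the bulky electron-rich biarylphosphine serves the iodide flanked by two alkoxy groups.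

Step 6
Reactants: 8 methyl 2-[2-(benzyloxy)-3-(3-hydroxy-3-methylbutyl)-4,5-dimethoxyphenyl]acetate; 9 methyl phenyl sulfone
Product: 11 1-[2-(benzyloxy)-3-(3-hydroxy-3-methylbutyl)-4,5-dimethoxyphenyl]-3-(phenylsulfonyl)propan-2-one, via [(phenylsulfonyl)methyl]lithium 10 (not isolated)
Conditions: 9 (3.5 equiv), n-BuLi (3.3 equiv), THF, −78 °C; then 8, −78 → −20 °C; aq NH4Cl
Reagents that add atoms: none
Why: Claisen-type acylation of the α-lithiated sulfone by the methyl ester: at −78 °C carbonyl addition should outrun enolisation of the arylacetate (as in the analogous preparation of β-keto phosphonates from arylacetates), the β-keto sulfone is shielded from over-addition as its enolate, and the surplus base covers the alkoxide.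

Step 7
Reactants: 11 1-[2-(benzyloxy)-3-(3-hydroxy-3-methylbutyl)-4,5-dimethoxyphenyl]-3-(phenylsulfonyl)propan-2-one
Product: 13 3-[2-(benzyloxy)-3-(3-hydroxy-3-methylbutyl)-4,5-dimethoxyphenyl]-5-(phenylsulfonyl)-4H-pyran-4-one, via bis-enaminone 12 (not isolated)
Conditions: Me2NCH(OMe)2 (neat, excess), 100 °C; evaporate; then 1 M HCl, THF, rt
Reagents that add atoms: N,N-dimethylformamide dimethyl acetal, COC(OC)N(C)C; water, O
Why: Amide-acetal condensation at both methylene groups of a 1,3-disubstituted acetone (the sulfonyl-activated one first, the benzylic one on heating, as in deoxybenzoin-to-isoflavone chemistry), then acid hydrolysis of one enamine and 6-endo-trig O-cyclisation with loss of dimethylamine, is the standard entry to 3,5-disubstituted 4-pyranones; dilute acid at room temperature should spare the tertiary alcohol.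

Step 8
Reactants: 14 methyl acetoacetate
Product: 15 methyl 3-(trimethylsilyloxy)but-2-enoate
Conditions: TMSCl, Et3N, hexane, rt
Reagents that add atoms: chlorotrimethylsilane, C[Si](C)(C)Cl
Why: O-silylation of the enol of the β-keto ester should give the silyl enol ether.

Step 9
Reactants: 15 methyl 3-(trimethylsilyloxy)but-2-enoate
Product: 17 (1E)-1-methoxy-1,3-bis(trimethylsilyloxy)buta-1,3-diene, via lithium dienolate 16 (not isolated)
Conditions: LiN(iPr)2, THF, −78 °C; then TMSCl, −78 °C → rt; distil
Reagents that add atoms: chlorotrimethylsilane, C[Si](C)(C)Cl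
Why: γ-Deprotonation by the lithium amide gives the extended ester dienolate, whose O-silylation at the ester oxygen should furnish the 1,1,3-trioxygenated diene, to be used freshly distilled.

Step 10
Reactants: 13 3-[2-(benzyloxy)-3-(3-hydroxy-3-methylbutyl)-4,5-dimethoxyphenyl]-5-(phenylsulfonyl)-4H-pyran-4-one; 17 (1E)-1-methoxy-1,3-bis(trimethylsilyloxy)buta-1,3-diene
Product: 20 3-[2-(benzyloxy)-3-(3-hydroxy-3-methylbutyl)-4,5-dimethoxyphenyl]-5,7-dihydroxy-4H-chromen-4-one, via O-silylated pyranone 18 (not isolated), via sulfonyl cycloadduct 19 (not isolated)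
Conditions: N,O-bis(trimethylsilyl)acetamide, toluene, 60 °C; then 17 (3 equiv), −20 °C → rt; then DBU, 50 °C; then citric acid, MeOH/THF, rt
Reagents that add atoms: none
Why: Proposed new method: the diene should add across the C5=C6 bond of pyranone 18 (the future C4a=C8a bond) in a polarised, probably asynchronous [4+2] process, its CH2 terminus (future C8) bonding to C6 (future C8a) and the sulfonyl-bearing C5 (future C4a) to the ketene-acetal carbon (future C5), so that ring A closes as a six-membered carbocycle either in concert or, if stepwise, by a 6-(enolexo)-exo-trig closure of the sulfonyl-stabilised carbanion onto the oxocarbenium carbon, giving adduct 19. The closest known reaction types are the cycloadditions of 1,1,3-trioxygenated silyloxydienes with 2-haloquinones and with 3-sulfinyl- or 3-sulfonylchromones, which give anthraquinones and xanthones after loss of HX; a monocyclic 4-pyranone has not been used as the dienophile. Collapse of the C5 silyl ketal with loss of MeOSiMe3, DBU-promoted loss of benzenesulfinic acid across C4a–C8a (anti after epimerisation of C8a through reversible oxa-Michael opening, or syn, in either case driven by aromatisation) and enolisation should aromatise the new ring, and the mild acid work-up strips the remaining trimethylsilyl groups, so that both phenols and the tertiary alcohol emerge free. No stereocentre has to be controlled, because those of 19 at C4a, C5 and C8a are all erased on aromatisation. Site selectivity and orientation are needed: the sulfone makes C6 the only carbon that is beta to two acceptors, C2 is damped by the donor aryl ring on C3, and the nucleophilic CH2 end of the diene therefore goes to C6, which places the two oxygens at C5 and C7. Lewis-acid-free conditions in toluene and prior silylation of the tertiary hydroxyl are chosen so that the first C–C bond is not followed by protonation or by irreversible retro-oxa-Michael opening of the heterocycle.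

Step 11
Reactants: 20 3-[2-(benzyloxy)-3-(3-hydroxy-3-methylbutyl)-4,5-dimethoxyphenyl]-5,7-dihydroxy-4H-chromen-4-one
Product: 21 5,7-dihydroxy-3-[2-hydroxy-3-(3-hydroxy-3-methylbutyl)-4,5-dimethoxyphenyl]-4H-chromen-4-one
Conditions: H2 (1 atm), 10% Pd/C, EtOAc/MeOH, rt
Reagents that add atoms: none
Why: Catalytic hydrogenolysis should cleave the aryl benzyl ether under neutral conditions much faster than it touches the C2=C3 bond of the isoflavone (a vinylogous ester), and the absence of acid keeps the freed 2'-hydroxyl from closing a chroman onto the tertiary alcohol.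

Compound list
1 | 2-hydroxy-4,5-dimethoxybenzaldehyde | O=Cc1cc(OC)c(OC)cc1O | starting material
2 | 2-hydroxy-3-iodo-4,5-dimethoxybenzaldehyde | O=Cc1cc(OC)c(OC)c(I)c1O | intermediate
3 | 2-(benzyloxy)-3-iodo-4,5-dimethoxybenzaldehyde | O=Cc1cc(OC)c(OC)c(I)c1OCc1ccccc1 | intermediate
4 | 2-(benzyloxy)-3-iodo-4,5-dimethoxy-1-[2-(methylsulfanyl)-2-(methylsulfinyl)ethenyl]benzene (alkene isomers, racemic at sulfur) | COc1cc(C=C(SC)S(C)=O)c(OCc2ccccc2)c(I)c1OC | intermediate
5 | methyl 2-[2-(benzyloxy)-3-iodo-4,5-dimethoxyphenyl]acetate | COC(=O)Cc1cc(OC)c(OC)c(I)c1OCc1ccccc1 | intermediate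
6 | 2-methylbut-3-en-2-ol | C=CC(C)(C)O | starting material
7 | B-(3-hydroxy-3-methylbutyl)-9-borabicyclo[3.3.1]nonane | CC(C)(O)CCB1C2CCCC1CCC2 | intermediate
8 | methyl 2-[2-(benzyloxy)-3-(3-hydroxy-3-methylbutyl)-4,5-dimethoxyphenyl]acetate | COC(=O)Cc1cc(OC)c(OC)c(CCC(C)(C)O)c1OCc1ccccc1 | intermediate
9 | methyl phenyl sulfone | CS(=O)(=O)c1ccccc1 | starting material
10 | [(phenylsulfonyl)methyl]lithium | [Li]CS(=O)(=O)c1ccccc1 | intermediate
11 | 1-[2-(benzyloxy)-3-(3-hydroxy-3-methylbutyl)-4,5-dimethoxyphenyl]-3-(phenylsulfonyl)propan-2-one | O=C(Cc1cc(OC)c(OC)c(CCC(C)(C)O)c1OCc1ccccc1)CS(=O)(=O)c1ccccc1 | intermediate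
12 | 2-[2-(benzyloxy)-3-(3-hydroxy-3-methylbutyl)-4,5-dimethoxyphenyl]-1,5-bis(dimethylamino)-4-(phenylsulfonyl)penta-1,4-dien-3-one (alkene isomers) | CN(C)C=C(C(=O)C(=CN(C)C)S(=O)(=O)c1ccccc1)c1cc(OC)c(OC)c(CCC(C)(C)O)c1OCc1ccccc1 | intermediate
13 | 3-[2-(benzyloxy)-3-(3-hydroxy-3-methylbutyl)-4,5-dimethoxyphenyl]-5-(phenylsulfonyl)-4H-pyran-4-one | O=c1c(-c2cc(OC)c(OC)c(CCC(C)(C)O)c2OCc2ccccc2)cocc1S(=O)(=O)c1ccccc1 | intermediate
14 | methyl acetoacetate | COC(=O)CC(C)=O | starting material
15 | methyl 3-(trimethylsilyloxy)but-2-enoate (alkene isomers) | COC(=O)C=C(C)O[Si](C)(C)C | intermediate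
16 | lithium 1-methoxy-3-(trimethylsilyloxy)buta-1,3-dien-1-olate | [Li]OC(OC)=CC(=C)O[Si](C)(C)C | intermediate
17 | (1E)-1-methoxy-1,3-bis(trimethylsilyloxy)buta-1,3-diene | C=C(O[Si](C)(C)C)/C=C(\OC)O[Si](C)(C)C | intermediate
18 | 3-{2-(benzyloxy)-4,5-dimethoxy-3-[3-methyl-3-(trimethylsilyloxy)butyl]phenyl}-5-(phenylsulfonyl)-4H-pyran-4-one | C[Si](C)(C)OC(C)(C)CCc1c(OC)c(OC)cc(-c2cocc(S(=O)(=O)c3ccccc3)c2=O)c1OCc1ccccc1 | intermediate
19 | 3-{2-(benzyloxy)-4,5-dimethoxy-3-[3-methyl-3-(trimethylsilyloxy)butyl]phenyl}-5-methoxy-4a-(phenylsulfonyl)-5,7-bis(trimethylsilyloxy)-4a,5,8,8a-tetrahydro-4H-chromen-4-one (racemic, mixture of diastereomers; all stereocentres are lost in the same step) | COC1(O[Si](C)(C)C)C=C(O[Si](C)(C)C)CC2OC=C(c3cc(OC)c(OC)c(CCC(C)(C)O[Si](C)(C)C)c3OCc3ccccc3)C(=O)C12S(=O)(=O)c1ccccc1 | intermediate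
20 | 3-[2-(benzyloxy)-3-(3-hydroxy-3-methylbutyl)-4,5-dimethoxyphenyl]-5,7-dihydroxy-4H-chromen-4-one | COc1cc(-c2coc3cc(O)cc(O)c3c2=O)c(OCc2ccccc2)c(CCC(C)(C)O)c1OC | intermediate
21 | 5,7-dihydroxy-3-[2-hydroxy-3-(3-hydroxy-3-methylbutyl)-4,5-dimethoxyphenyl]-4H-chromen-4-one (achiral) | COc1cc(-c2coc3cc(O)cc(O)c3c2=O)c(O)c(CCC(C)(C)O)c1OC | target

Total step count: 11. Longest linear sequence: 9 steps (steps 1–7, 10 and 11); steps 8 and 9 make the diene in a side branch.

Steps most likely to fail

Step 10 (ring A annulation, proposed new method). The closure may not follow the first C–C bond: the intermediate may open the heterocycle by retro-oxa-Michael reaction faster than C4a closes on C5, or the sulfinate may not be eliminated, so that no aromatic ring A forms. The fallback uses a known oxidative chalcone rearrangement, sets out from aldehyde 3 and returns to the route at target 21. Claisen–Schmidt condensation of 3 with 1-[2,4-bis(benzyloxy)-6-hydroxyphenyl]ethanone (KOH, EtOH, rt) should give the chalcone (2E)-1-[2,4-bis(benzyloxy)-6-hydroxyphenyl]-3-[2-(benzyloxy)-3-iodo-4,5-dimethoxyphenyl]prop-2-en-1-one F1. Oxidative 1,2-aryl shift with Tl(NO3)3·3H2O in MeOH/HC(OMe)3 should give the acetal 1-[2,4-bis(benzyloxy)-6-hydroxyphenyl]-2-[2-(benzyloxy)-3-iodo-4,5-dimethoxyphenyl]-3,3-dimethoxypropan-1-one F2. HCl in MeOH at reflux should close it to 5,7-bis(benzyloxy)-3-[2-(benzyloxy)-3-iodo-4,5-dimethoxyphenyl]-4H-chromen-4-one F3. B-alkyl Suzuki–Miyaura coupling with borane 7 (made from 6 as in step 5) should give 5,7-bis(benzyloxy)-3-[2-(benzyloxy)-3-(3-hydroxy-3-methylbutyl)-4,5-dimethoxyphenyl]-4H-chromen-4-one F4. Hydrogenolysis of the three benzyl ethers (H2, 10% Pd/C, EtOAc/MeOH) then gives 21.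

Step 7 (pyranone formation). The second condensation may stall because the sulfonyl enaminone formed first lowers the acidity of the benzylic CH2, and prolonged heating or liberated dimethylamine may degrade the electrophilic sulfonyl pyranone. The fallback sets out from keto sulfone 11 and returns at pyranone 13. One equivalent of Me2NCH(OMe)2 (CH2Cl2, rt) should give only the mono-enaminone 1-[2-(benzyloxy)-3-(3-hydroxy-3-methylbutyl)-4,5-dimethoxyphenyl]-4-(dimethylamino)-3-(phenylsulfonyl)but-3-en-2-one F5. Irreversible deprotonation with LiN(SiMe3)2 (2.2 equiv, THF, −78 °C) and Claisen formylation with ethyl formate should give the hydroxymethylene ketone 2-[2-(benzyloxy)-3-(3-hydroxy-3-methylbutyl)-4,5-dimethoxyphenyl]-5-(dimethylamino)-1-hydroxy-4-(phenylsulfonyl)penta-1,4-dien-3-one F6. On acidification (AcOH, THF, rt) this should close by addition–elimination with loss of dimethylamine to 13.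

Step 5 (B-alkyl coupling). Oxidative addition and transmetalation at the iodide flanked by two alkoxy groups may be slow, so that protodeiodination of 5 or β-hydride loss from the alkylpalladium takes over; the free hydroxyl may also consume the borane. The fallback sets out from iodide 5 and alkenol 6 and returns at 8. A Heck reaction (Pd(OAc)2, Bu4NCl, NaHCO3, DMF, 80 °C) should give methyl 2-{2-(benzyloxy)-3-[(1E)-3-hydroxy-3-methylbut-1-en-1-yl]-4,5-dimethoxyphenyl}acetate F7. Hydrogenation of the alkene with H2 and RhCl(PPh3)3 (benzene/EtOH, rt), which leaves the aryl benzyl ether intact, should then give 8.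

Further compounds
F1 | step 10 | (2E)-1-[2,4-bis(benzyloxy)-6-hydroxyphenyl]-3-[2-(benzyloxy)-3-iodo-4,5-dimethoxyphenyl]prop-2-en-1-one | COc1cc(/C=C/C(=O)c2c(O)cc(OCc3ccccc3)cc2OCc2ccccc2)c(OCc2ccccc2)c(I)c1OC
F2 | step 10 | 1-[2,4-bis(benzyloxy)-6-hydroxyphenyl]-2-[2-(benzyloxy)-3-iodo-4,5-dimethoxyphenyl]-3,3-dimethoxypropan-1-one (racemic) | COc1cc(C(C(OC)OC)C(=O)c2c(O)cc(OCc3ccccc3)cc2OCc2ccccc2)c(OCc2ccccc2)c(I)c1OC
F3 | step 10 | 5,7-bis(benzyloxy)-3-[2-(benzyloxy)-3-iodo-4,5-dimethoxyphenyl]-4H-chromen-4-one | COc1cc(-c2coc3cc(OCc4ccccc4)cc(OCc4ccccc4)c3c2=O)c(OCc2ccccc2)c(I)c1OC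
F4 | step 10 | 5,7-bis(benzyloxy)-3-[2-(benzyloxy)-3-(3-hydroxy-3-methylbutyl)-4,5-dimethoxyphenyl]-4H-chromen-4-one | COc1cc(-c2coc3cc(OCc4ccccc4)cc(OCc4ccccc4)c3c2=O)c(OCc2ccccc2)c(CCC(C)(C)O)c1OC
F5 | step 7 | 1-[2-(benzyloxy)-3-(3-hydroxy-3-methylbutyl)-4,5-dimethoxyphenyl]-4-(dimethylamino)-3-(phenylsulfonyl)but-3-en-2-one | CN(C)C=C(C(=O)Cc1cc(OC)c(OC)c(CCC(C)(C)O)c1OCc1ccccc1)S(=O)(=O)c1ccccc1
F6 | step 7 | 2-[2-(benzyloxy)-3-(3-hydroxy-3-methylbutyl)-4,5-dimethoxyphenyl]-5-(dimethylamino)-1-hydroxy-4-(phenylsulfonyl)penta-1,4-dien-3-one | CN(C)C=C(C(=O)C(=CO)c1cc(OC)c(OC)c(CCC(C)(C)O)c1OCc1ccccc1)S(=O)(=O)c1ccccc1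
F7 | step 5 | methyl 2-{2-(benzyloxy)-3-[(1E)-3-hydroxy-3-methylbut-1-en-1-yl]-4,5-dimethoxyphenyl}acetate | COC(=O)Cc1cc(OC)c(OC)c(/C=C/C(C)(C)O)c1OCc1ccccc1
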